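A direct plan would build rings B and C together at the end from squaric acid pieces (ring A: terminal aryl ether ring; ring B: central benzene ring; ring C: quinone).
The ring A phenol would be joined to 3-chloro-4-methylcyclobutenedione A1 to give aryl methylsemisquarate A2.
One flask would then take A2, an alkenyllithium, more A1 and more alkenyllithium to the O-linked bis(4-alkenylcyclobutenone) A3.
Heating would expand both four-membered rings to triphenol A4, to be oxidised at ring C and methylated at ring B in the same pot.
Its first weak step would be the one-flask addition, carbinolate capture and second addition: three selective events without precedent, a labile tertiary allylic ester and two uncontrolled carbinol centres.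
Its second would be the twofold ring expansion with oxidation and methylation: both rings would close last, on the most precious material, with three phenolic oxygens told apart only by rates.
Its third would be the three-step making of A1 (methyl addition, hydrolysis, chlorination): many steps for a four-carbon reagent.

**Plan of the new route**
Cuts: first the B6–O–quinone bond (phenoxide of 17 plus bromoquinone 19), then ring B itself across B2–B3, B1–B6 and B5–B6 into aryl propynyl ether 6, alkenyl(methoxy)carbene complex 14 and one CO ligand.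
Enabling feature: around ring B the atoms read B6(O)–B1(OAr)–B2(Me)–B3(OMe)–B4(H)–B5(iPr). This is a hydroquinone monomethyl ether whose free oxygen lies next to the aryloxy carbon, which is the pattern CO–alkyne–carbene carbon–alkene that a Dötz benzannulation writes.
Ring order: ring A (from thymol), then ring B built onto the oxygen of ring A from three components, then ring C attached last as a ready-made quinone from the same phenol 3.
No cyclobutenone, no one-flask triple addition and no late double ring closure occur. B3–OMe and B6–OH leave the benzannulation already differentiated and the quinone enters at its final oxidation level, so no late oxidation or selective methylation is needed.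

Key step: step 6

Remark: the target has no stereocentre; thymol, trichloroethylene, Cr(CO)6 and 2-methylpropanal are taken as commercial.

Step 1
Reactants: 1 thymol (5-methyl-2-(propan-2-yl)phenol)
Product: 3 4-methoxy-5-methyl-2-(propan-2-yl)phenol, via quinone monoketal 2 (not isolated)
Conditions: PhI(OAc)2 (2.1 equiv), MeOH, 0 °C to rt; then Zn dust, AcOH, rt
Reagents that add atoms: methanol (CO)
Why: Oxidative dearomatisation of the para-unsubstituted phenol by PhI(OAc)2 in methanol gives the p-quinone monoketal 2, and zinc reduction rearomatises it with loss of one methanol, so the methoxy group ends up para to the hydroxyl (next to the ring methyl) without any regiochemical choice.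

Step 2
Reactants: 3 4-methoxy-5-methyl-2-(propan-2-yl)phenol
Product: 4 1-{[(E)-1,2-dichloroethenyl]oxy}-4-methoxy-5-methyl-2-(propan-2-yl)benzene
Conditions: Cl2C=CHCl (1.5 equiv), K2CO3 (2 equiv), DMF, 70 °C, Ar
Reagents that add atoms: trichloroethylene (ClC=C(Cl)Cl)
Why: Base-mediated dehydrochlorination of trichloroethylene gives dichloroacetylene in situ, to which the phenoxide adds in anti fashion to give the (E)-1,2-dichlorovinyl ether, the established entry from phenols to aryl ynol ethers.

Step 3
Reactants: 4 aryl (E)-1,2-dichlorovinyl ether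
Product: 6 1-methoxy-2-methyl-5-(propan-2-yl)-4-(prop-1-yn-1-yloxy)benzene, via lithium aryloxyacetylide 5 (not isolated)
Conditions: n-BuLi (2.3 equiv), THF, −78 to −40 °C; then MeI (5 equiv), DMPU (3 equiv), −78 °C to rt; Et3N-deactivated silica
Reagents that add atoms: iodomethane (CI)
Why: n-BuLi effects elimination of HCl and chlorine–lithium exchange to the lithium aryloxyacetylide 5, which is C-methylated by iodomethane (ynol ether synthesis from 1,2-dichlorovinyl ethers); the O-aryl group has no β-hydrogen, so the ynol ether cannot fragment to a ketene by a retro-ene reaction.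

Step 4
Reactants: 7 hexacarbonylchromium Cr(CO)6
Product: 9 pentacarbonyl(1-methoxyethylidene)chromium, via lithium acetylchromate 8 (not isolated)
Conditions: MeLi (1.0 equiv), Et2O, rt; then Me3OBF4 (1.3 equiv), H2O, 0 °C; pentane extraction
Reagents that add atoms: methyllithium ([Li]C); trimethyloxonium tetrafluoroborate (C[O+](C)C.F[B-](F)(F)F)
Why: Classical Fischer carbene synthesis, in which methyllithium adds to a carbonyl ligand and the resulting acyl chromate is O-methylated by the oxonium salt.

Step 5
Reactants: 9 pentacarbonyl(1-methoxyethylidene)chromium; 10 2-methylpropanal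
Product: 14 pentacarbonyl[(2E)-1-methoxy-4-methylpent-2-en-1-ylidene]chromium, via lithium carbene anion 11 (not isolated), via aldol adduct 12 (not isolated), via mesylate 13 (not isolated)
Conditions: n-BuLi (1.0 equiv), THF, −78 °C; 10 premixed with BF3·OEt2 (1.2 equiv each), −78 °C; AcOH quench; crude 12, MsCl (1.5 equiv), Et3N (3 equiv), CH2Cl2, 0 °C
Reagents that add atoms: none
Why: The α-hydrogens of the methylcarbene complex are strongly acidic, its anion adds to the Lewis-acid-activated aldehyde (aldol reaction of a Fischer carbene "enolate"), and mesylation with E1cB elimination gives the conjugated (E)-alkenylcarbene; the racemic carbinol centre of 12 is destroyed.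

Step 6
Reactants: 6 aryl prop-1-ynyl ether; 14 pentacarbonyl[(2E)-1-methoxy-4-methylpent-2-en-1-ylidene]chromium
Product: 17 4-methoxy-2-[4-methoxy-5-methyl-2-(propan-2-yl)phenoxy]-3-methyl-6-(propan-2-yl)phenol, via chromium-bound dienylketene 15 (not isolated), via arene tricarbonylchromium complex 16 (not isolated)
Conditions: 14 (1.3 equiv), THF (0.05 M, degassed), Ar, 50 °C, 16 h; then air, EtOAc, rt; SiO2
Reagents that add atoms: none
Why: Proposed new method: the closest known reaction is the Dötz benzannulation of alkenyl(methoxy)carbene chromium complexes with internal alkynes to 4-methoxyphenols, here run with an aryl 1-propynyl ether as the alkyne. Thermal loss of one CO from 14, alkyne coordination and insertion should bond the nucleophilic methyl-bearing alkyne carbon to the electrophilic carbene carbon (bond B2–B3) and make the aryloxy-bearing carbon the new donor-stabilised chromium-bound carbon, as ynamines insert; CO insertion there (bond B1–B6) gives the dienylketene complex 15. Ring B then closes by thermal 6π electrocyclisation of 15 between the ketene carbon and the isopropyl-bearing alkene terminus (bond B5–B6), and tautomerisation of the cyclohexadienone gives the phenol, set free from 16 by air. No stereocentre results, since the only sp3 ring carbon of the dienone (B5) is aromatised. The step needs regioselective insertion, which the oxygen donor and the steric rule (larger aryloxy group next to the CO-derived carbon) direct the same way, and benzannulation instead of arrest after insertion or cyclopentannulation, which an alkenyl complex in THF and the weak donor power of the aryloxy group should secure. The methoxy group arrives on B3 and the free hydroxyl on B6, so the two para oxygens of ring B are differentiated without a protecting group or a selective alkylation.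

Step 7
Reactants: 3 4-methoxy-5-methyl-2-(propan-2-yl)phenol
Product: 19 2-bromo-3-methyl-6-(propan-2-yl)cyclohexa-2,5-diene-1,4-dione, via bromophenol 18 (not isolated)
Conditions: NBS (1.0 equiv), MeCN, 0 °C, dark; then H2O, PhI(OAc)2 (1.1 equiv), 0 °C
Reagents that add atoms: N-bromosuccinimide (O=C1CCC(=O)N1Br); water (O)
Why: Electrophilic bromination goes to the only free position ortho to the hydroxyl (the other free carbon is meta to OH and flanked by the isopropyl group), and PhI(OAc)2 in aqueous acetonitrile then oxidises the p-methoxyphenol to the p-quinone with loss of methanol (oxidative demethylation), which fixes the bromine next to the ring methyl.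

Step 8
Reactants: 17 ring A–ring B phenol; 19 2-bromo-3-methyl-6-(propan-2-yl)cyclohexa-2,5-diene-1,4-dione
Product: 21 CNP0335608.0 (target), via sodium phenoxide 20 (not isolated)
Conditions: NaH (1.05 equiv), THF, 0 °C; then 19 (1.2 equiv) in DMF, −40 to 0 °C, Ar, dark
Reagents that add atoms: none
Why: Addition–elimination (vinylogous acyl substitution) of a phenoxide at the bromine-bearing carbon of a 2-bromo-1,4-benzoquinone is the standard route to aryloxyquinones; here the phenoxide can react only at oxygen because both ortho carbons and the para carbon are substituted, loss of bromide makes attack at C–Br irreversible whereas O-addition at the free CH beside the isopropyl group is reversible, and the quinone enters at its final oxidation level.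

## Compound list
1 | thymol (5-methyl-2-(propan-2-yl)phenol) | CC(C)c1ccc(C)cc1O | starting material
2 | 4,4-dimethoxy-5-methyl-2-(propan-2-yl)cyclohexa-2,5-dien-1-one | COC1(OC)C=C(C(C)C)C(=O)C=C1C | intermediate
3 | 4-methoxy-5-methyl-2-(propan-2-yl)phenol | COc1cc(C(C)C)c(O)cc1C | intermediate
4 | 1-{[(E)-1,2-dichloroethenyl]oxy}-4-methoxy-5-methyl-2-(propan-2-yl)benzene | Cl/C=C(/Cl)Oc1cc(C)c(OC)cc1C(C)C | intermediate
5 | lithium [4-methoxy-5-methyl-2-(propan-2-yl)phenoxy]acetylide | [Li]C#COc1cc(C)c(OC)cc1C(C)C | intermediate
6 | 1-methoxy-2-methyl-5-(propan-2-yl)-4-(prop-1-yn-1-yloxy)benzene | CC#COc1cc(C)c(OC)cc1C(C)C | intermediate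
7 | hexacarbonylchromium Cr(CO)6 | [Cr].[C-]#[O+].[C-]#[O+].[C-]#[O+].[C-]#[O+].[C-]#[O+].[C-]#[O+] | starting material
8 | lithium acetylpentacarbonylchromate | [Li+].CC(=O)[Cr-].[C-]#[O+].[C-]#[O+].[C-]#[O+].[C-]#[O+].[C-]#[O+] | intermediate
9 | pentacarbonyl(1-methoxyethylidene)chromium | COC(C)=[Cr].[C-]#[O+].[C-]#[O+].[C-]#[O+].[C-]#[O+].[C-]#[O+] | intermediate
10 | 2-methylpropanal | CC(C)C=O | starting material
11 | lithium pentacarbonyl(1-methoxyethenyl)chromate | [Li+].C=C(OC)[Cr-].[C-]#[O+].[C-]#[O+].[C-]#[O+].[C-]#[O+].[C-]#[O+] | intermediate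
12 | pentacarbonyl(3-hydroxy-1-methoxy-4-methylpentylidene)chromium (racemic) | COC(CC(O)C(C)C)=[Cr].[C-]#[O+].[C-]#[O+].[C-]#[O+].[C-]#[O+].[C-]#[O+] | intermediate
13 | pentacarbonyl[1-methoxy-4-methyl-3-(methylsulfonyloxy)pentylidene]chromium (racemic) | COC(CC(OS(C)(=O)=O)C(C)C)=[Cr].[C-]#[O+].[C-]#[O+].[C-]#[O+].[C-]#[O+].[C-]#[O+] | intermediate
14 | pentacarbonyl[(2E)-1-methoxy-4-methylpent-2-en-1-ylidene]chromium | COC(/C=C/C(C)C)=[Cr].[C-]#[O+].[C-]#[O+].[C-]#[O+].[C-]#[O+].[C-]#[O+] | intermediate
15 | (3E,5E)-4-methoxy-2-[4-methoxy-5-methyl-2-(propan-2-yl)phenoxy]-3,7-dimethylocta-1,3,5-trien-1-one bound to Cr(CO)3 | O=C=C(Oc1cc(C)c(OC)cc1C(C)C)/C(C)=C(OC)\C=C\C(C)C.[Cr].[C-]#[O+].[C-]#[O+].[C-]#[O+] | intermediate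
16 | tricarbonylchromium η6-complex of phenol 17 | COc1cc(C(C)C)c(O)c(Oc2cc(C)c(OC)cc2C(C)C)c1C.[Cr].[C-]#[O+].[C-]#[O+].[C-]#[O+] | intermediate
17 | 4-methoxy-2-[4-methoxy-5-methyl-2-(propan-2-yl)phenoxy]-3-methyl-6-(propan-2-yl)phenol | COc1cc(C(C)C)c(O)c(Oc2cc(C)c(OC)cc2C(C)C)c1C | intermediate
18 | 2-bromo-4-methoxy-3-methyl-6-(propan-2-yl)phenol | COc1cc(C(C)C)c(O)c(Br)c1C | intermediate
19 | 2-bromo-3-methyl-6-(propan-2-yl)cyclohexa-2,5-diene-1,4-dione | CC1=C(Br)C(=O)C(C(C)C)=CC1=O | intermediate
20 | sodium 4-methoxy-2-[4-methoxy-5-methyl-2-(propan-2-yl)phenoxy]-3-methyl-6-(propan-2-yl)phenoxide | [Na+].[O-]c1c(C(C)C)cc(OC)c(C)c1Oc1cc(C)c(OC)cc1C(C)C | intermediate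
21 | CNP0335608.0, 2-{4-methoxy-2-[4-methoxy-5-methyl-2-(propan-2-yl)phenoxy]-3-methyl-6-(propan-2-yl)phenoxy}-3-methyl-6-(propan-2-yl)cyclohexa-2,5-diene-1,4-dione (achiral) | COc1cc(C(C)C)c(Oc2c(C)c(OC)cc(C(C)C)c2OC2=C(C)C(=O)C=C(C(C)C)C2=O)cc1C | target

**Count and risks**
Total steps: 8. Longest linear sequence: 5 steps (1, 2, 3, 6, 8).

Steps most likely to fail:

1. Step 6 (benzannulation with an aryl ynol ether). The alkyne may insert with the opposite orientation, or the sequence may stop after insertion (stable alkoxycarbene, cyclobutenone or furan formation) instead of going on to CO insertion and ring closure. The fallback uses known chemistry and sets out from 3 and 19. Phenol 3 and bromoquinone 19 (K2CO3, DMF, 0 °C) would give by addition–elimination the aryloxyquinone 2-[4-methoxy-5-methyl-2-(propan-2-yl)phenoxy]-3-methyl-6-(propan-2-yl)cyclohexa-2,5-diene-1,4-dione F1. Reduction with aqueous Na2S2O4 would give the hydroquinone 2-[4-methoxy-5-methyl-2-(propan-2-yl)phenoxy]-3-methyl-6-(propan-2-yl)benzene-1,4-diol F2. Methylation with Me2SO4 (1.0 equiv) and K2CO3 in acetone should take place at the hydroxyl flanked by methyl and hydrogen, the other one being shielded by the isopropyl and aryloxy groups, and the route is rejoined at 17.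

2. Step 8 (phenoxide plus bromoquinone). Electron transfer from the very electron-rich phenoxide to the quinone, or slow substitution between two doubly ortho-substituted partners, may outrun the addition–elimination. The fallback sets out from 17 and builds ring C on its oxygen instead of attaching it. KH and trichloroethylene in THF would give the (E)-1,2-dichlorovinyl ether of 17 F3. n-BuLi and then MeI would give the prop-1-ynyl ether of 17 F4. Benzannulation with 14 under the conditions of step 6 (validated by then on the close relative 6) would give the trimer phenol 4-methoxy-2-{4-methoxy-2-[4-methoxy-5-methyl-2-(propan-2-yl)phenoxy]-3-methyl-6-(propan-2-yl)phenoxy}-3-methyl-6-(propan-2-yl)phenol F5. Oxidative demethylation of its only free p-methoxyphenol ring with PhI(OAc)2 in MeCN/H2O would come back to the route at 21.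

3. Step 5 (aldol condensation on the carbene complex). Proton transfer from the enolisable aldehyde to the carbene anion, retro-aldol cleavage or incomplete elimination may erode the conversion. The fallback sets out from 7 and makes the alkenyl group first. 3-Methylbut-1-yne F6 would be hydrozirconated with Cp2Zr(H)Cl and iodinated (I2) to (E)-1-iodo-3-methylbut-1-ene F7. Iodine–lithium exchange (t-BuLi, 2 equiv, Et2O, −78 °C) would give (E)-3-methylbut-1-en-1-yllithium F8. Addition to Cr(CO)6 (7) would give lithium pentacarbonyl[(2E)-4-methylpent-2-enoyl]chromate F9, and O-methylation with Me3OBF4 would rejoin the route at 14.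

## Further compounds
F1 | step 6 | 2-[4-methoxy-5-methyl-2-(propan-2-yl)phenoxy]-3-methyl-6-(propan-2-yl)cyclohexa-2,5-diene-1,4-dione | COc1cc(C(C)C)c(OC2=C(C)C(=O)C=C(C(C)C)C2=O)cc1C
F2 | step 6 | 2-[4-methoxy-5-methyl-2-(propan-2-yl)phenoxy]-3-methyl-6-(propan-2-yl)benzene-1,4-diol | COc1cc(C(C)C)c(Oc2c(C)c(O)cc(C(C)C)c2O)cc1C
F3 | step 8 | (E)-1,2-dichlorovinyl ether of 17 | Cl/C=C(/Cl)Oc1c(C(C)C)cc(OC)c(C)c1Oc1cc(C)c(OC)cc1C(C)C
F4 | step 8 | prop-1-ynyl ether of 17 | CC#COc1c(C(C)C)cc(OC)c(C)c1Oc1cc(C)c(OC)cc1C(C)C
F5 | step 8 | 4-methoxy-2-{4-methoxy-2-[4-methoxy-5-methyl-2-(propan-2-yl)phenoxy]-3-methyl-6-(propan-2-yl)phenoxy}-3-methyl-6-(propan-2-yl)phenol | COc1cc(C(C)C)c(O)c(Oc2c(C(C)C)cc(OC)c(C)c2Oc2cc(C)c(OC)cc2C(C)C)c1C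
F6 | step 5 | 3-methylbut-1-yne | CC(C)C#C
F7 | step 5 | (E)-1-iodo-3-methylbut-1-ene | I/C=C/C(C)C
F8 | step 5 | (E)-3-methylbut-1-en-1-yllithium | [Li]/C=C/C(C)C
F9 | step 5 | lithium pentacarbonyl[(2E)-4-methylpent-2-enoyl]chromate | [Li+].CC(C)/C=C/C(=O)[Cr-].[C-]#[O+].[C-]#[O+].[C-]#[O+].[C-]#[O+].[C-]#[O+]
A1 | direct plan | 3-chloro-4-methylcyclobut-3-ene-1,2-dione | CC1=C(Cl)C(=O)C1=O
A2 | direct plan | 3-[4-methoxy-5-methyl-2-(propan-2-yl)phenoxy]-4-methylcyclobut-3-ene-1,2-dione | COc1cc(C(C)C)c(OC2=C(C)C(=O)C2=O)cc1C
A3 | direct plan | O-linked bis(4-alkenylcyclobutenone) carbinol (diastereomer mixture) | OC1(C(=C)C(C)C)C(=O)C(C)=C1OC1(C(=C)C(C)C)C(=O)C(C)=C1Oc1cc(C)c(OC)cc1C(C)C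
A4 | direct plan | 3-{4-hydroxy-2-[4-methoxy-5-methyl-2-(propan-2-yl)phenoxy]-3-methyl-6-(propan-2-yl)phenoxy}-2-methyl-5-(propan-2-yl)benzene-1,4-diol | COc1cc(C(C)C)c(Oc2c(C)c(O)cc(C(C)C)c2Oc2c(C)c(O)cc(C(C)C)c2O)cc1C
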